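**Plan**

-   Retrosynthetic cuts: the acrylate C=C (the danshensu ester C–O is made beforehand on a malonate half-ester), then O1–C2 and C2–C3 of the coumarin, then the vinyl–O bond to the vanillin ring, then the styryl C=C on ring A.
-   Enabling feature: in the 3-aryloxycoumarin the carbonyl carbon C2 has only two skeletal neighbours, ring oxygen O1 and C3, and C3 already carries the ether oxygen. Taking C2 out as carbon monoxide leaves a ring-A phenol and an (E)-aryl styryl ether whose vinylic C–H (the future C3) lies cis to ring A.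
-   Forward order: ring-A aldehyde to (E)-vinyl iodide, copper O-vinylation of vanillin, unmasking of the phenol, then rhodium-catalysed cyclocarbonylation to close the pyranone. This is the only ring built; the three benzene rings are bought.
-   The chain is then joined: demethylation, Knoevenagel–Doebner condensation with the malonate half-ester of allyl-protected danshensu, and deallylation.
-   Stereochemistry: the single stereocenter is bought as sodium (R)-danshensu and no bond to it is ever broken. The E enol ether comes from Takai olefination and is kept through the copper coupling; the E acrylate comes from the decarboxylative condensation.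

Key step: step 5

Assumption: commercial sodium danshensu is the (2R) salt, which is the configuration of the target's only stereocenter; "allyl" means prop-2-en-1-yl throughout.

**Route**

Step 1
Reactants: 1 2-hydroxy-4,5-dimethoxybenzaldehyde
Product: 2 4,5-dimethoxy-2-(allyloxy)benzaldehyde
Conditions: allyl bromide (1.3 equiv), K2CO3 (2 equiv), DMF, 50 °C
Reagents that add atoms: allyl bromide, C=CCBr
Why: Williamson ether synthesis on the salicylaldehyde phenoxide masks the future directing phenol, which would otherwise compete with vanillin in step 3, as an ether that zerovalent palladium later removes without acid.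

Step 2
Reactants: 2 4,5-dimethoxy-2-(allyloxy)benzaldehyde
Product: 3 1-[(E)-2-iodoethenyl]-4,5-dimethoxy-2-(allyloxy)benzene
Conditions: CrCl2 (6 equiv), CHI3 (2 equiv), THF–1,4-dioxane, 0 °C to rt, dark
Reagents that add atoms: iodoform, IC(I)I
Why: Takai olefination, in which the gem-dichromium species from CHI3 and CrCl2 adds to the aldehyde and the β-oxido adduct eliminates through its less hindered anti-periplanar arrangement to give the E-vinyl iodide, with aryl and allyl ethers inert to CrCl2.

Step 3
Reactants: 3 1-[(E)-2-iodoethenyl]-4,5-dimethoxy-2-(allyloxy)benzene; 4 vanillin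
Product: 5 4-{[(E)-2-[4,5-dimethoxy-2-(allyloxy)phenyl]ethenyl]oxy}-3-methoxybenzaldehyde
Conditions: CuI (10 mol%), N,N-dimethylglycine hydrochloride (30 mol%), Cs2CO3 (2 equiv), 1,4-dioxane, 80 °C, argon
Reagents that add atoms: none
Why: Ullmann-type copper-catalysed C–O coupling of a phenol with a vinyl iodide, which proceeds with retention of alkene geometry and tolerates the formyl group, so the E enol ether needed in step 5 is fixed here.

Step 4
Reactants: 5 4-{[(E)-2-[4,5-dimethoxy-2-(allyloxy)phenyl]ethenyl]oxy}-3-methoxybenzaldehyde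
Product: 6 4-{[(E)-2-(2-hydroxy-4,5-dimethoxyphenyl)ethenyl]oxy}-3-methoxybenzaldehyde
Conditions: Pd(PPh3)4 (2 mol%), K2CO3 (3 equiv), MeOH–THF, rt; pH 7 buffer work-up, product used at once
Reagents that add atoms: none
Why: Tsuji–Trost deallylation, in which zerovalent palladium ionises the aryl allyl ether to a π-allyl complex that methanol captures, under basic conditions that leave the acid-sensitive enol ether and the aldehyde alone.

Step 5
Reactants: 6 4-{[(E)-2-(2-hydroxy-4,5-dimethoxyphenyl)ethenyl]oxy}-3-methoxybenzaldehyde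
Product: 7 4-[(6,7-dimethoxy-2-oxo-2H-chromen-3-yl)oxy]-3-methoxybenzaldehyde
Conditions: [Cp*RhCl2]2 (2.5 mol%), Cu(OAc)2 (2.2 equiv), NaOAc (1 equiv), CO (1 atm), MeCN, 85 °C
Reagents that add atoms: carbon monoxide, [C-]#[O+]
Why: Acetate-assisted ligand exchange binds the phenoxide of 6 to trivalent rhodium, and concerted metalation–deprotonation then cleaves the vinylic C–H on the aryloxy-bearing carbon, the one C–H that the E geometry places cis to ring A, to give a six-membered oxarhodacycle. Carbon monoxide inserts into the Rh–C(vinyl) bond (forming C2–C3), C–O reductive elimination from the seven-membered acyl rhodacycle forms O1–C2, and Cu(OAc)2 returns the monovalent rhodium so released to the trivalent state. The closest known reaction is the oxidative cyclocarbonylation of 2-alkenylphenols to coumarins by phenol-directed alkenyl C–H activation under [Cp*RhCl2]2 or Pd(OAc)2 with a copper oxidant, applied here to an alkene whose terminus carries an aryloxy group. The pyranone closes as a formal five-plus-one annulation, the ring-forming event being the lactonising C–O reductive elimination at the metal, and no stereocenter is created. The step needs site selectivity for the vinylic C–H over the arene and formyl C–H bonds, which chelation secures because only that C–H gives a six-membered metallacycle from the phenoxide, and it needs the E alkene geometry, which steps 2 and 3 supply. The inductive pull of the aryloxy oxygen makes this C–H more acidic and should ease metalation, while the acetate buffer keeps strong acid out so that the phenol does not add to the enol ether.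

Step 6
Reactants: 7 4-[(6,7-dimethoxy-2-oxo-2H-chromen-3-yl)oxy]-3-methoxybenzaldehyde
Product: 8 4-[(6,7-dihydroxy-2-oxo-2H-chromen-3-yl)oxy]-3-hydroxybenzaldehyde
Conditions: BBr3 (8 equiv), CH2Cl2, −78 °C to rt; then ice–water
Reagents that add atoms: none
Why: Lewis-acid ether cleavage, in which bromide attacks the O-methyl carbon of each boron-complexed aryl methyl ether, while the sp2 C–O bonds of the coumarinyl aryl ether, the lactone and the aldehyde (as a reversible boron adduct) return intact on hydrolysis.

Step 7
Reactants: 9 sodium (R)-danshensu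
Product: 10 allyl (2R)-3-[3,4-bis(allyloxy)phenyl]-2-hydroxypropanoate
Conditions: allyl bromide (3.5 equiv), K2CO3 (2.5 equiv), DMF, rt to 40 °C, argon
Reagents that add atoms: allyl bromide, C=CCBr
Why: SN2 O-alkylation of the carboxylate and of the two phenoxides (Williamson etherification), in which carbonate does not deprotonate the secondary alcohol, so it stays free and the stereocenter is untouched.

Step 8
Reactants: 10 allyl (2R)-3-[3,4-bis(allyloxy)phenyl]-2-hydroxypropanoate; 11 Meldrum's acid
Product: 12 3-{[(2R)-3-[3,4-bis(allyloxy)phenyl]-1-oxo-1-(allyloxy)propan-2-yl]oxy}-3-oxopropanoic acid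
Conditions: toluene, 105 °C
Reagents that add atoms: none
Why: Ring-opening alcoholysis of Meldrum's acid by the secondary alcohol, with loss of acetone, gives the malonic half-ester by O-acylation only, so the configuration is retained.

Step 9
Reactants: 8 4-[(6,7-dihydroxy-2-oxo-2H-chromen-3-yl)oxy]-3-hydroxybenzaldehyde; 12 3-{[(2R)-3-[3,4-bis(allyloxy)phenyl]-1-oxo-1-(allyloxy)propan-2-yl]oxy}-3-oxopropanoic acid
Product: 14 allyl (2R)-3-[3,4-bis(allyloxy)phenyl]-2-{[(2E)-3-{4-[(6,7-dihydroxy-2-oxo-2H-chromen-3-yl)oxy]-3-hydroxyphenyl}prop-2-enoyl]oxy}propanoate, via arylidenemalonic half-ester 13 (not isolated)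
Conditions: pyridine, piperidine (0.2 equiv), 50 °C, argon; then cold 1 M HCl work-up
Reagents that add atoms: none
Why: Knoevenagel–Doebner condensation of a malonic half-ester, a reaction known with unprotected hydroxybenzaldehydes, in which the piperidine-derived iminium condenses with the active methylene and decarboxylation in pyridine gives the thermodynamically favoured E cinnamate, so the ester needs no separate acylation and the phenols need no protection.

Step 10
Reactants: 14 allyl (2R)-3-[3,4-bis(allyloxy)phenyl]-2-{[(2E)-3-{4-[(6,7-dihydroxy-2-oxo-2H-chromen-3-yl)oxy]-3-hydroxyphenyl}prop-2-enoyl]oxy}propanoate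
Product: 15 (2R)-3-(3,4-dihydroxyphenyl)-2-{[(2E)-3-{4-[(6,7-dihydroxy-2-oxo-2H-chromen-3-yl)oxy]-3-hydroxyphenyl}prop-2-enoyl]oxy}propanoic acid
Conditions: Pd(PPh3)4 (5 mol%), morpholine (9 equiv), THF, rt, argon; then 1 M HCl to pH 2–3, reversed-phase chromatography
Reagents that add atoms: none
Why: Tsuji–Trost deallylation, in which zerovalent palladium ionises the allyl ester and both aryl allyl ethers and morpholine traps the π-allyl complexes at room temperature, conditions that should leave the cinnamate ester, the lactone and the stereocenter unchanged.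

**Compound list**

1 | 2-hydroxy-4,5-dimethoxybenzaldehyde | COc1cc(O)c(C=O)cc1OC | starting material
2 | 4,5-dimethoxy-2-(allyloxy)benzaldehyde | COc1cc(OCC=C)c(C=O)cc1OC | intermediate
3 | 1-[(E)-2-iodoethenyl]-4,5-dimethoxy-2-(allyloxy)benzene | COc1cc(OCC=C)c(/C=C/I)cc1OC | intermediate
4 | vanillin (4-hydroxy-3-methoxybenzaldehyde) | COc1cc(C=O)ccc1O | starting material
5 | 4-{[(E)-2-[4,5-dimethoxy-2-(allyloxy)phenyl]ethenyl]oxy}-3-methoxybenzaldehyde | COc1cc(C=O)ccc1O/C=C/c1cc(OC)c(OC)cc1OCC=C | intermediate
6 | 4-{[(E)-2-(2-hydroxy-4,5-dimethoxyphenyl)ethenyl]oxy}-3-methoxybenzaldehyde | COc1cc(C=O)ccc1O/C=C/c1cc(OC)c(OC)cc1O | intermediate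
7 | 4-[(6,7-dimethoxy-2-oxo-2H-chromen-3-yl)oxy]-3-methoxybenzaldehyde | COc1cc(C=O)ccc1Oc1cc2cc(OC)c(OC)cc2oc1=O | intermediate
8 | 4-[(6,7-dihydroxy-2-oxo-2H-chromen-3-yl)oxy]-3-hydroxybenzaldehyde | O=Cc1ccc(Oc2cc3cc(O)c(O)cc3oc2=O)c(O)c1 | intermediate
9 | sodium (2R)-3-(3,4-dihydroxyphenyl)-2-hydroxypropanoate (sodium (R)-danshensu) | O[C@H](Cc1ccc(O)c(O)c1)C(=O)[O-].[Na+] | starting material
10 | allyl (2R)-3-[3,4-bis(allyloxy)phenyl]-2-hydroxypropanoate | O[C@H](Cc1ccc(OCC=C)c(OCC=C)c1)C(=O)OCC=C | intermediate
11 | Meldrum's acid (2,2-dimethyl-1,3-dioxane-4,6-dione) | CC1(C)OC(=O)CC(=O)O1 | starting material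
12 | 3-{[(2R)-3-[3,4-bis(allyloxy)phenyl]-1-oxo-1-(allyloxy)propan-2-yl]oxy}-3-oxopropanoic acid (hydrogen malonate of 10) | OC(=O)CC(=O)O[C@H](Cc1ccc(OCC=C)c(OCC=C)c1)C(=O)OCC=C | intermediate
13 | 2-({4-[(6,7-dihydroxy-2-oxo-2H-chromen-3-yl)oxy]-3-hydroxyphenyl}methylidene)-3-oxo-3-{[(2R)-3-[3,4-bis(allyloxy)phenyl]-1-oxo-1-(allyloxy)propan-2-yl]oxy}propanoic acid (arylidenemalonic half-ester; C=C geometry not defined) | OC(=O)C(=Cc1ccc(Oc2cc3cc(O)c(O)cc3oc2=O)c(O)c1)C(=O)O[C@H](Cc1ccc(OCC=C)c(OCC=C)c1)C(=O)OCC=C | intermediate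
14 | allyl (2R)-3-[3,4-bis(allyloxy)phenyl]-2-{[(2E)-3-{4-[(6,7-dihydroxy-2-oxo-2H-chromen-3-yl)oxy]-3-hydroxyphenyl}prop-2-enoyl]oxy}propanoate | O=C(/C=C/c1ccc(Oc2cc3cc(O)c(O)cc3oc2=O)c(O)c1)O[C@H](Cc1ccc(OCC=C)c(OCC=C)c1)C(=O)OCC=C | intermediate
15 | (2R)-3-(3,4-dihydroxyphenyl)-2-{[(2E)-3-{4-[(6,7-dihydroxy-2-oxo-2H-chromen-3-yl)oxy]-3-hydroxyphenyl}prop-2-enoyl]oxy}propanoic acid | O=C(/C=C/c1ccc(Oc2cc3cc(O)c(O)cc3oc2=O)c(O)c1)O[C@H](Cc1ccc(O)c(O)c1)C(=O)O | target

**Step count and risks**

Total step count: 10. Longest linear sequence: 8 steps (steps 1–6, 9 and 10, from compound 1); the danshensu branch (steps 7 and 8) joins at step 9.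

Steps most likely to fail:

1.  Step 5. The phenol may add to the enol ether (a five-membered closure with loss of the vanillin phenoxide, ending in a benzofuran) faster than the cis vinylic C–H is metalated, or the rhodacycle may be protonated back before carbon monoxide inserts. The fallback sets out from vanillin 4 and builds the pyranone by condensation instead. Compound 4 is O-alkylated with chloroacetic acid (NaOH, water, reflux) to (4-formyl-2-methoxyphenoxy)acetic acid F1. F1 is esterified with the phenol of 1 (EDC hydrochloride, DMAP, CH2Cl2) to 2-formyl-4,5-dimethoxyphenyl (4-formyl-2-methoxyphenoxy)acetate F2. DBU in MeCN then closes the ring by intramolecular aldol condensation of the aryloxyacetate methylene onto the ortho formyl group, with dehydration. This comes back to the route at coumarin 7.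

2.  Step 3. The formyl-bearing, ortho-substituted phenoxide is a weak nucleophile, so C–O coupling may be slow enough for base-induced dehydroiodination to the arylalkyne or erosion of the E geometry to take over. The fallback sets out from aldehyde 2 and reverses the polarity of the vinyl partner. Takai–Utimoto boryl-olefination (Cl2CHBpin, CrCl2, LiI, THF) gives 2-[(E)-2-(4,5-dimethoxy-2-(allyloxy)phenyl)ethenyl]-4,4,5,5-tetramethyl-1,3,2-dioxaborolane F3. Chan–Lam coupling of F3 with vanillin 4 (Cu(OAc)2, Et3N, 4 Å molecular sieves, CH2Cl2, air, rt) forms the enol ether with retention of geometry. This comes back to the route at compound 5.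

3.  Step 9. Phenoxide formation in the amine medium may deactivate the aldehyde and tie up the piperidine, so condensation stalls, and prolonged heating then invites aminolysis or epimerisation of the α-acyloxy ester. The fallback sets out from triol 8 and separates C=C formation from ester formation. Allyl bromide and K2CO3 in DMF give 3-(allyloxy)-4-{[6,7-bis(allyloxy)-2-oxo-2H-chromen-3-yl]oxy}benzaldehyde F4. Doebner condensation with malonic acid (pyridine, piperidine, 90 °C) passes through the arylidenemalonic acid F5, which is not isolated, to (2E)-3-[3-(allyloxy)-4-{[6,7-bis(allyloxy)-2-oxo-2H-chromen-3-yl]oxy}phenyl]prop-2-enoic acid F6. Steglich esterification of F6 with alcohol 10 (EDC hydrochloride, DMAP, CH2Cl2) gives the hexa-allyl ester F7. Deallylation of F7 with Pd(PPh3)4 and morpholine, as in step 10, comes back to the route at the target 15.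

**Further compounds**

F1 | step 5 | (4-formyl-2-methoxyphenoxy)acetic acid | COc1cc(C=O)ccc1OCC(=O)O
F2 | step 5 | 2-formyl-4,5-dimethoxyphenyl (4-formyl-2-methoxyphenoxy)acetate | COc1cc(C=O)ccc1OCC(=O)Oc1cc(OC)c(OC)cc1C=O
F3 | step 3 | 2-[(E)-2-(4,5-dimethoxy-2-(allyloxy)phenyl)ethenyl]-4,4,5,5-tetramethyl-1,3,2-dioxaborolane | COc1cc(OCC=C)c(/C=C/B2OC(C)(C)C(C)(C)O2)cc1OC
F4 | step 9 | 3-(allyloxy)-4-{[6,7-bis(allyloxy)-2-oxo-2H-chromen-3-yl]oxy}benzaldehyde | C=CCOc1cc(C=O)ccc1Oc1cc2cc(OCC=C)c(OCC=C)cc2oc1=O
F5 | step 9 | 2-({3-(allyloxy)-4-{[6,7-bis(allyloxy)-2-oxo-2H-chromen-3-yl]oxy}phenyl}methylidene)propanedioic acid | C=CCOc1cc(C=C(C(=O)O)C(=O)O)ccc1Oc1cc2cc(OCC=C)c(OCC=C)cc2oc1=O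
F6 | step 9 | (2E)-3-[3-(allyloxy)-4-{[6,7-bis(allyloxy)-2-oxo-2H-chromen-3-yl]oxy}phenyl]prop-2-enoic acid | C=CCOc1cc(/C=C/C(=O)O)ccc1Oc1cc2cc(OCC=C)c(OCC=C)cc2oc1=O
F7 | step 9 | allyl (2R)-3-[3,4-bis(allyloxy)phenyl]-2-{[(2E)-3-[3-(allyloxy)-4-{[6,7-bis(allyloxy)-2-oxo-2H-chromen-3-yl]oxy}phenyl]prop-2-enoyl]oxy}propanoate | O=C(/C=C/c1ccc(Oc2cc3cc(OCC=C)c(OCC=C)cc3oc2=O)c(OCC=C)c1)O[C@H](Cc1ccc(OCC=C)c(OCC=C)c1)C(=O)OCC=C
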